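**Assumption:** germacrane numbering is used for all intermediates (C12 = lactone carbonyl, C13 = exocyclic CH2, C14/C15 = methyls on C10/C4); the SMILES is read as 1R,6R,7R,8R,10R with a (2S,3R)-2,3-dimethyloxirane-2-carboxylate on O-8 (1β,10α-epoxide, 6α-O, H-7α, 8β-O, 2Z,4Z).

## Retrosynthetic overview

1. Cut the C8–O ester last: 8β-alcohol plus (2S,3R)-2,3-dimethyloxirane-2-carboxylic acid, the latter from Sharpless epoxidation of tiglyl alcohol and oxidation.
2. The 2Z olefin comes from semi-hydrogenation of a ring alkyne; the alkyne masks it so that no (Z,Z)-dienal, which would scramble through oxa-6π closure and reopening, is ever handled.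
3. Key cut: C6–C7 and the lactone C12–O6 bond together. An open-chain bromomethyl-enoate/enynal closes under CrCl2 to a cyclodecenyne and the α-methylene-γ-lactone in one operation, setting C6 and C7.
4. The open chain comes from Shi epoxidation (C1, C10) of a dienyne, made by Sonogashira coupling of an E-vinyl iodide with commercial (Z)-3-methylpent-2-en-4-yn-1-ol; C11–C13 come from a Baylis–Hillman reaction and C8 from (S)-glycidol.
5. Ring order: 1,10-epoxide, then ten-membered carbocycle and γ-lactone simultaneously, then the side-chain epoxide arrives pre-formed with the acid.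

## Route

Step 1
Reactants: 1 (S)-glycidol; 2 lithium acetylide–ethylenediamine complex
Product: 3 (2R)-pent-4-yne-1,2-diol
Conditions: LiC≡CH·H2NCH2CH2NH2 (3 equiv), DMSO, 0 °C to 25 °C; then H2O
Reagents that add atoms: none
Why: SN2 opening of the epoxide at its CH2 terminus by acetylide (epoxide alkynylation) leaves the carbinol centre, the future C8 (R), untouched, and the degenerate Payne shift of the glycidol alkoxide leads to the same enantiomer.

Step 2
Reactants: 3 (2R)-pent-4-yne-1,2-diol
Product: 4 (4R)-4,5-bis(triethylsilyloxy)pent-1-yne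
Conditions: Et3SiCl (2.2 equiv), imidazole, CH2Cl2, 0 °C to 25 °C
Reagents that add atoms: chlorotriethylsilane, CC[Si](Cl)(CC)CC
Why: Imidazole-promoted silyl ether formation on both hydroxyls; no stereocentre is affected.

Step 3
Reactants: 4 (4R)-4,5-bis(triethylsilyloxy)pent-1-yne
Product: 6 (1E,4R)-1-iodo-2-methyl-4,5-bis(triethylsilyloxy)pent-1-ene, via alkenylalane 5 (not isolated)
Conditions: AlMe3 (2.5 equiv), Cp2ZrCl2 (0.25 equiv), CH2Cl2, 0 °C to 25 °C; then I2, THF, −30 °C
Reagents that add atoms: trimethylaluminium, C[Al](C)C; iodine, II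
Why: Negishi zirconium-catalysed carboalumination adds CH3 and Al syn across the terminal alkyne (CH3 to the internal carbon) and iodinolysis of the C–Al bond goes with retention, which fixes the E-trisubstituted C1=C10 olefin and brings in C14.

Step 4
Reactants: 6 (1E,4R)-1-iodo-2-methyl-4,5-bis(triethylsilyloxy)pent-1-ene
Product: 7 (2R,4E)-5-iodo-4-methyl-2-(triethylsilyloxy)pent-4-enal
Conditions: (COCl)2, DMSO, CH2Cl2, −78 °C to −30 °C; then Et3N, −78 °C to 0 °C
Reagents that add atoms: none
Why: Under Swern conditions a primary triethylsilyl ether is cleaved and oxidised to the aldehyde while the secondary one survives, and the cold, non-epimerising protocol keeps the α-silyloxy centre (C8).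

Step 5
Reactants: 7 (2R,4E)-5-iodo-4-methyl-2-(triethylsilyloxy)pent-4-enal; 8 methyl acrylate
Product: 9 methyl (3RS,4R,6E)-3-hydroxy-7-iodo-6-methyl-2-methylidene-4-(triethylsilyloxy)hept-6-enoate
Conditions: DABCO (1 equiv), methyl acrylate (10 equiv, neat), 25 °C, 5–7 d
Reagents that add atoms: none
Why: Morita–Baylis–Hillman reaction installs C11–C13; the new carbinol centre (C7) forms as an epimer mixture that does not matter because it becomes sp2 in step 9.

Step 6
Reactants: 9 methyl (3RS,4R,6E)-3-hydroxy-7-iodo-6-methyl-2-methylidene-4-(triethylsilyloxy)hept-6-enoate; 10 (2Z)-3-methylpent-2-en-4-yn-1-ol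
Product: 11 methyl (3RS,4R,6E,10Z)-3,12-dihydroxy-6,10-dimethyl-2-methylidene-4-(triethylsilyloxy)dodeca-6,10-dien-8-ynoate
Conditions: Pd(PPh3)2Cl2 (3 mol%), CuI (6 mol%), Et3N, THF (degassed), 25 °C
Reagents that add atoms: none
Why: Sonogashira coupling (zerovalent palladium, copper acetylide) joins the sp2 and sp carbons with retention of the E-iodide and Z-enynol geometries, and it is placed before the epoxidation because propargylic epoxides ionise with zerovalent palladium.

Step 7
Reactants: 11 methyl (3RS,4R,6E,10Z)-3,12-dihydroxy-6,10-dimethyl-2-methylidene-4-(triethylsilyloxy)dodeca-6,10-dien-8-ynoate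
Product: 12 methyl (3RS,4R)-3-hydroxy-5-[(2R,3R)-3-[(3Z)-5-hydroxy-3-methylpent-3-en-1-yn-1-yl]-2-methyloxiran-2-yl]-2-methylidene-4-(triethylsilyloxy)pentanoate
Conditions: D-fructose-derived Shi ketone (0.3 equiv), Oxone (2KHSO5·KHSO4·K2SO4), K2CO3, Bu4NHSO4, MeCN–CH2(OMe)2–aq. Na2B4O7 buffer (pH 10.5), 0 °C
Reagents that add atoms: potassium peroxymonosulfate, [K+].[O-]S(=O)(=O)OO
Why: Shi epoxidation, in which the chiral dioxirane attacks the most electron-rich olefin, the trisubstituted enyne C1=C10 (C4=C5 carries a deactivating allylic C–O bond and the acrylate is electron-poor), through the spiro transition state that turns E-olefins of this pattern into (R,R)-epoxides, so C1 and C10 are set by the catalyst.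

Step 8
Reactants: 12 methyl (3RS,4R)-3-hydroxy-5-[(2R,3R)-3-[(3Z)-5-hydroxy-3-methylpent-3-en-1-yn-1-yl]-2-methyloxiran-2-yl]-2-methylidene-4-(triethylsilyloxy)pentanoate
Product: 13 methyl (3RS,4R)-3-hydroxy-2-methylidene-5-[(2R,3R)-2-methyl-3-[(3Z)-3-methyl-5-oxopent-3-en-1-yn-1-yl]oxiran-2-yl]-4-(triethylsilyloxy)pentanoate
Conditions: MnO2 (20 equiv), CH2Cl2, 25 °C; filtered and used directly
Reagents that add atoms: none
Why: Allylic oxidation with MnO2 takes the primary enynyl alcohol much faster than the electron-poor secondary Baylis–Hillman carbinol and, being neutral, keeps the Z-enal and the acid-labile γ,δ-epoxy alcohol intact.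

Step 9
Reactants: 13 methyl (3RS,4R)-3-hydroxy-2-methylidene-5-[(2R,3R)-2-methyl-3-[(3Z)-3-methyl-5-oxopent-3-en-1-yn-1-yl]oxiran-2-yl]-4-(triethylsilyloxy)pentanoate
Product: 14 methyl (2Z,4R)-2-(bromomethyl)-5-[(2R,3R)-2-methyl-3-[(3Z)-3-methyl-5-oxopent-3-en-1-yn-1-yl]oxiran-2-yl]-4-(triethylsilyloxy)pent-2-enoate
Conditions: NBS, Me2S, CH2Cl2, −20 °C to 0 °C
Reagents that add atoms: N-bromosuccinimide, BrN1C(=O)CCC1=O
Why: Corey–Kim-type activation of the Baylis–Hillman alcohol as an alkoxysulfonium salt followed by SN2' attack of bromide gives the rearranged primary allylic bromide as the favoured Z-isomer (C8 cis to CH2Br) under neutral conditions.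

Step 10
Reactants: 14 methyl (2Z,4R)-2-(bromomethyl)-5-[(2R,3R)-2-methyl-3-[(3Z)-3-methyl-5-oxopent-3-en-1-yn-1-yl]oxiran-2-yl]-4-(triethylsilyloxy)pent-2-enoate
Product: 16 (1R,6R,7S,8R,10R)-1,10-epoxy-8-(triethylsilyloxy)germacra-4Z,11(13)-dien-2-yn-12,6-olide, via chromium alkoxide 15 (not isolated)
Conditions: CrCl2 (8 equiv), THF–DMF 10:1, 0.002 M (syringe pump, 10 h), 25 °C; then aq. NH4Cl, silica gel
Reagents that add atoms: none
Why: Intramolecular Nozaki–Hiyama–Kishi-type 2-(methoxycarbonyl)allylation with in situ lactonisation (Dreiding–Schmidt type), in which the equilibrating allylchromium adds to the enynal through a chair transition state with both ring branches (C5 and C8) equatorial, giving the anti adduct and hence the trans-fused lactone (H-6β, H-7α), while allylic 1,3-strain with the ester holds H-8 in the C7=C11 plane so that the new bond forms anti to the C8–C9 bond on the face flanked by the silyloxy group (8β-O cis to C11), and the trivalent chromium alkoxide then closes onto the methyl ester, so the ten-membered ring and the γ-lactone form in one operation.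

Step 11
Reactants: 16 (1R,6R,7S,8R,10R)-1,10-epoxy-8-(triethylsilyloxy)germacra-4Z,11(13)-dien-2-yn-12,6-olide
Product: 17 (1R,6R,7R,8R,10R)-1,10-epoxy-8-hydroxygermacra-4Z,11(13)-dien-2-yn-12,6-olide
Conditions: HF·pyridine, pyridine, THF, 0 °C
Reagents that add atoms: none
Why: Fluoride-mediated silyl ether cleavage, done at this stage because the alkynyl epoxide tolerates buffered HF·pyridine better than the later dienyl epoxide; no stereocentre is affected (the C7 descriptor changes only through priorities).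

Step 12
Reactants: 17 (1R,6R,7R,8R,10R)-1,10-epoxy-8-hydroxygermacra-4Z,11(13)-dien-2-yn-12,6-olide
Product: 18 (1R,6R,7R,8R,10R)-1,10-epoxy-8-hydroxygermacra-2Z,4Z,11(13)-trien-12,6-olide
Conditions: H2 (1 atm), Pd/CaCO3 poisoned with Pb(OAc)2, quinoline, EtOAc, 0 °C; stopped after 1 equiv H2
Reagents that add atoms: none
Why: Lindlar semi-hydrogenation delivers H2 syn to the strained ring alkyne, much faster than to the conjugated exocyclic methylene, and in the ten-membered ring this can only give the 2Z olefin.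

Step 13
Reactants: 19 (2E)-2-methylbut-2-en-1-ol (tiglyl alcohol)
Product: 20 [(2R,3R)-2,3-dimethyloxiran-2-yl]methanol
Conditions: Ti(OiPr)4 (10 mol%), D-(−)-diisopropyl tartrate (12 mol%), t-BuOOH, 4 Å molecular sieves, CH2Cl2, −20 °C
Reagents that add atoms: tert-butyl hydroperoxide, CC(C)(C)OO
Why: Sharpless asymmetric epoxidation of the E-allylic alcohol, where D-(−)-tartrate gives the (2R,3R)-epoxy alcohol (L-(+)-tartrate gives 2S,3S) and the stereospecific syn oxygen transfer keeps the two methyl groups cis.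

Step 14
Reactants: 20 [(2R,3R)-2,3-dimethyloxiran-2-yl]methanol
Product: 21 (2S,3R)-2,3-dimethyloxirane-2-carboxylic acid
Conditions: TEMPO (10 mol%), PhI(OAc)2 (2.2 equiv), MeCN–H2O (pH 7 phosphate buffer), 25 °C
Reagents that add atoms: water, O
Why: TEMPO/PhI(OAc)2 oxidation of the primary alcohol through the aldehyde hydrate to the acid leaves both epoxide carbons untouched (C2 becomes S only because CO2H now outranks C3).

Step 15
Reactants: 18 (1R,6R,7R,8R,10R)-1,10-epoxy-8-hydroxygermacra-2Z,4Z,11(13)-trien-12,6-olide; 21 (2S,3R)-2,3-dimethyloxirane-2-carboxylic acid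
Product: 23 (1R,6R,7R,8R,10R)-8-[(2S,3R)-2,3-dimethyloxirane-2-carbonyloxy]-1,10-epoxygermacra-2Z,4Z,11(13)-trien-12,6-olide, via mixed anhydride 22 (not isolated)
Conditions: 2,4,6-trichlorobenzoyl chloride, Et3N, THF, 25 °C; then 18, DMAP, toluene, 25 °C
Reagents that add atoms: none
Why: Yamaguchi esterification (mixed anhydride, DMAP acyl transfer) acylates the 8β-hydroxyl with retention at C8 and at both epoxide carbons of the acid.

## Compound list

1 | (S)-glycidol, (2S)-oxiran-2-ylmethanol | OC[C@H]1CO1 | starting material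
2 | lithium acetylide–ethylenediamine complex | [Li+].[C-]#C.NCCN | starting material
3 | (2R)-pent-4-yne-1,2-diol | C#CC[C@@H](O)CO | intermediate
4 | (4R)-4,5-bis(triethylsilyloxy)pent-1-yne | C#CC[C@@H](O[Si](CC)(CC)CC)CO[Si](CC)(CC)CC | intermediate
5 | alkenylalane, dimethyl[(1E,4R)-2-methyl-4,5-bis(triethylsilyloxy)pent-1-en-1-yl]alane | C[Al](C)/C=C(\C)C[C@@H](O[Si](CC)(CC)CC)CO[Si](CC)(CC)CC | intermediate (not isolated)
6 | (1E,4R)-1-iodo-2-methyl-4,5-bis(triethylsilyloxy)pent-1-ene | I/C=C(\C)C[C@@H](O[Si](CC)(CC)CC)CO[Si](CC)(CC)CC | intermediate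
7 | (2R,4E)-5-iodo-4-methyl-2-(triethylsilyloxy)pent-4-enal | I/C=C(\C)C[C@@H](O[Si](CC)(CC)CC)C=O | intermediate
8 | methyl acrylate | C=CC(=O)OC | starting material
9 | methyl (3RS,4R,6E)-3-hydroxy-7-iodo-6-methyl-2-methylidene-4-(triethylsilyloxy)hept-6-enoate (C3 epimer mixture) | I/C=C(\C)C[C@@H](O[Si](CC)(CC)CC)C(O)C(=C)C(=O)OC | intermediate
10 | (2Z)-3-methylpent-2-en-4-yn-1-ol | OC/C=C(C)\C#C | starting material
11 | methyl (3RS,4R,6E,10Z)-3,12-dihydroxy-6,10-dimethyl-2-methylidene-4-(triethylsilyloxy)dodeca-6,10-dien-8-ynoate | OC/C=C(C)\C#C/C=C(\C)C[C@@H](O[Si](CC)(CC)CC)C(O)C(=C)C(=O)OC | intermediate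
12 | methyl (3RS,4R)-3-hydroxy-5-[(2R,3R)-3-[(3Z)-5-hydroxy-3-methylpent-3-en-1-yn-1-yl]-2-methyloxiran-2-yl]-2-methylidene-4-(triethylsilyloxy)pentanoate | OC/C=C(C)\C#C[C@H]1O[C@]1(C)C[C@@H](O[Si](CC)(CC)CC)C(O)C(=C)C(=O)OC | intermediate
13 | methyl (3RS,4R)-3-hydroxy-2-methylidene-5-[(2R,3R)-2-methyl-3-[(3Z)-3-methyl-5-oxopent-3-en-1-yn-1-yl]oxiran-2-yl]-4-(triethylsilyloxy)pentanoate | O=C/C=C(C)\C#C[C@H]1O[C@]1(C)C[C@@H](O[Si](CC)(CC)CC)C(O)C(=C)C(=O)OC | intermediate
14 | methyl (2Z,4R)-2-(bromomethyl)-5-[(2R,3R)-2-methyl-3-[(3Z)-3-methyl-5-oxopent-3-en-1-yn-1-yl]oxiran-2-yl]-4-(triethylsilyloxy)pent-2-enoate | O=C/C=C(C)\C#C[C@H]1O[C@]1(C)C[C@@H](O[Si](CC)(CC)CC)/C=C(\CBr)C(=O)OC | intermediate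
15 | chromium alkoxide: ring-closed methyl 2-(cyclodecenynyl)acrylate with C6–O–CrCl2 (trivalent chromium), lactone not yet closed | C=C(C(=O)OC)[C@H]1[C@H](O[Cr](Cl)Cl)/C=C(C)\C#C[C@H]2O[C@]2(C)C[C@H]1O[Si](CC)(CC)CC | intermediate (not isolated)
16 | (1R,6R,7S,8R,10R)-1,10-epoxy-8-(triethylsilyloxy)germacra-4Z,11(13)-dien-2-yn-12,6-olide (1β,10α-epoxide, 6α-O, H-7α, 8β-OSiEt3) | C=C1C(=O)O[C@@H]2/C=C(C)\C#C[C@H]3O[C@]3(C)C[C@@H](O[Si](CC)(CC)CC)[C@@H]12 | intermediate
17 | (1R,6R,7R,8R,10R)-1,10-epoxy-8-hydroxygermacra-4Z,11(13)-dien-2-yn-12,6-olide | C=C1C(=O)O[C@@H]2/C=C(C)\C#C[C@H]3O[C@]3(C)C[C@@H](O)[C@@H]12 | intermediate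
18 | (1R,6R,7R,8R,10R)-1,10-epoxy-8-hydroxygermacra-2Z,4Z,11(13)-trien-12,6-olide | C=C1C(=O)O[C@@H]2/C=C(C)\C=C/[C@H]3O[C@]3(C)C[C@@H](O)[C@@H]12 | intermediate
19 | (2E)-2-methylbut-2-en-1-ol (tiglyl alcohol) | C/C=C(\C)CO | starting material
20 | [(2R,3R)-2,3-dimethyloxiran-2-yl]methanol | OC[C@@]1(C)O[C@@H]1C | intermediate
21 | (2S,3R)-2,3-dimethyloxirane-2-carboxylic acid | OC(=O)[C@@]1(C)O[C@@H]1C | intermediate
22 | mixed anhydride of 21 with 2,4,6-trichlorobenzoic acid | O=C(OC(=O)c1c(Cl)cc(Cl)cc1Cl)[C@@]2(C)O[C@@H]2C | intermediate (not isolated)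
23 | CNP0122107.1, (1R,6R,7R,8R,10R)-8-[(2S,3R)-2,3-dimethyloxirane-2-carbonyloxy]-1,10-epoxygermacra-2Z,4Z,11(13)-trien-12,6-olide | C=C1C(=O)O[C@@H]2/C=C(C)\C=C/[C@H]3O[C@]3(C)C[C@@H](OC(=O)[C@@]3(C)O[C@@H]3C)[C@@H]12 | target

## Step count and risks

Total step count: 15. Longest linear sequence: 13 (steps 1–12 and 15); the acid 21 is made in 2 steps (13, 14).

**Step 10 (most likely to fail).** The closure builds a strained cyclodecenyne and sets C6 and C7 in one event. Zinc and indium 2-(alkoxycarbonyl)allyl reagents normally give the syn adduct and so the cis-fused lactone; the anti outcome assumed here rests on crotylchromium-type behaviour, and the C7 face rests on a conformational model. The fallback sets out from 14 and accepts the syn sense on purpose. Closure with indium powder in THF–H2O at 0.002 M should give the cis-fused 6-epi lactone F1. LiOH in THF–H2O at 0 °C opens it to the seco hydroxy acid F2. Mitsunobu lactonisation (PPh3, DIAD, THF, 0 °C) then inverts C6 and comes back to the route at 16.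

**Step 7.** The Shi epoxidation must choose C1=C10 over C4=C5 in a dienyne that carries a free allylic alcohol, and 12 is a γ,δ-epoxy alcohol that can cyclise to a tetrahydrofuran if exposed to acid. The fallback sets out from 11 and makes the selectivity substrate-controlled. Acetyl chloride (1.05 equiv) with 2,4,6-collidine in CH2Cl2 at −78 °C gives the primary monoacetate F3, whose C4=C5 bond is deactivated. The same Shi conditions then give the epoxy acetate F4. Methanolysis with catalytic K2CO3 in MeOH at 0 °C comes back to the route at 12.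

**Step 12.** Semi-hydrogenation could also touch the exocyclic methylene or hydrogenolyse the propargylic C–O bond. The fallback sets out from 16 and replaces hydrogenation by hydrosilylation and protodesilylation. BnMe2SiH with Pt2[(CH2=CHSiMe2)2O]3 (zerovalent platinum) in THF adds Si–H syn to the alkyne and gives the vinylsilane F5 (silicon expected at C3, remote from the epoxide). Bu4NF in THF at 0 °C then removes both the vinyl silicon (with retention, giving the 2Z olefin) and the triethylsilyl ether, and comes back to the route at 18.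

Further compounds
F1 | step 10 | 6-epi lactone, 6β-O cis-fused isomer of 16 | C=C1C(=O)O[C@H]2/C=C(C)\C#C[C@H]3O[C@]3(C)C[C@@H](O[Si](CC)(CC)CC)[C@@H]12
F2 | step 10 | seco hydroxy acid, 6-epi series, free C6–OH and acrylic acid | C=C(C(=O)O)[C@H]1[C@@H](O)/C=C(C)\C#C[C@H]2O[C@]2(C)C[C@H]1O[Si](CC)(CC)CC
F3 | step 7 | primary monoacetate of 11 | CC(=O)OC/C=C(C)\C#C/C=C(\C)C[C@@H](O[Si](CC)(CC)CC)C(O)C(=C)C(=O)OC
F4 | step 7 | epoxy acetate, O-acetate of 12 at the primary hydroxyl | CC(=O)OC/C=C(C)\C#C[C@H]1O[C@]1(C)C[C@@H](O[Si](CC)(CC)CC)C(O)C(=C)C(=O)OC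
F5 | step 12 | vinylsilane, 3-(benzyldimethylsilyl)-2E,4Z-diene from 16 | C=C1C(=O)O[C@@H]2/C=C(C)\C([Si](C)(C)Cc4ccccc4)=C/[C@H]3O[C@]3(C)C[C@@H](O[Si](CC)(CC)CC)[C@@H]12
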